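Count in units of E: one E.Q holds one and one E.E.Q holds two, and the share asked for is the E in E.Q over the E in both products.

    E + E.Q → E.E.Q (k1 = 2.27 /M/s)
    E + Q + E.Q → 2 E.Q (k2 = 16.6 /M²/s)
    E + G → E.G (k3 = 24.8 /M/s)
    E + Q → E.Q (k4 = 2.26 × 10⁻⁴ /M/s)

the same everywhere: G 0.0500 M; time 30 s
- midnight: E 0.10 M; Q 0.110 M; everything together at the start
- noon: E 0.10 M (fed, over 20 s); Q 0.110 M; all else is in the flask from the start; the feed brings no volume worth counting
- dawn: E 0.10 M; Q 0.110 M (fed, over 20 s); all else is in the flask from the start; the feed brings no volume worth counting

* the flask that comes out highest in share of E.Q in E.Q plus E.E.Q, or "all alike" when all lie within 1.5 percentage points (midnight / noon / dawn / all alike)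
* share of E.Q in E.Q plus E.E.Q at the end, midnight
* share of E.Q in E.Q plus E.E.Q at the end, noon
* share of E.Q in E.Q plus E.E.Q at the end, dawn

- a species is counted by the E in it: one E.E.Q counts as two
- run time (midnight): 30 s

Run midnight and noon on a clock of E summed over time, and hold Q at its charge. Take the direct step, E with Q to E.Q, by itself: its half-life for E is 460 min, so it is a slow seed, and it makes no E.E.Q, so the share is 100%. Add the loss step, E on E.Q to E.E.Q. With the charges as at midnight its half-life for E.Q is 3.1 s, shorter than the run, and with E held at 0.10 M the clock reaches 3.00 M·s and the share falls to 7.91%. The seed cancels in that ratio.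

Now add the copying step, where E, Q and E.Q give a second E.Q. What counts is the net loss constant, the loss step's constant less the copying step's constant times Q: 0.444 /M/s. It is positive, so E.Q heads for a ceiling (a steady-state level), seed over net loss, of 5.60 × 10⁻⁵ M, which is 0.0560% of the E charged. The share rises to 10.8%.

Last comes G, which takes E with a half-life of 0.56 s and leaves 0.0500 M at midnight. The clock shrinks to 1.50 M·s, and I get 20.9%. At noon I let G catch the fed E until 10.0 s, which shortens the clock to 0.750 M·s and gives 35.8%. Dawn I leave without a number.

The forecast says noon, with 20.6% at midnight, 33.1% at noon and 28.6% at dawn, holding the copying step “not truly autocatalytic here”. Its noon stands below mine, on a clock of 0.84, and its midnight stands below mine too.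

The simulation gives 20.6% at midnight, 33.1% at noon and 28.5% at dawn, so noon comes out highest. Left for 300 s, midnight holds E.Q at 0.0526% of the E charged, close to the reckoned 0.0560%. The neighbour of noon, charged with 0.44 M of Q, turns the constant to −5.03 /M/s, negative, so the reckoning gives no ceiling and the forecast's ground does not hold there. That flask ends with E.Q at 1.26%, above noon's ceiling, E.E.Q at 1.06%, and a share of 54.2%.

The numbers are made up; the flask was simulated.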